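**Retrosynthetic overview**
1. The target is an achiral, fully enolised 2-benzoylcyclohexane-1,3,5-trione. Only this one ring has to be built (the phenyl ring is bought), and it is closed in the last step.
2. Ring bond C2–C3 is cut first (Dieckmann-type Claisen closure). This gives an open-chain methyl 7-phenyl-3,5,7-trioxoheptanoate that already carries all three prenyl groups.
3. Ring bond C5–C6 is the key bond. After a ketone-to-carbinol adjustment at C5 it is cut as an intermolecular aldol addition of a 1,3-diketone dianion (fragment B) to a non-enolisable formyl ester (fragment A).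
4. Fragment A comes from dimethyl malonate by double prenylation, mono-reduction and oxidation. Fragment B comes from benzoylacetone by γ-prenylation of its dianion.

Assumption: the target has no stereocentre (C4 carries two identical prenyl groups), so it is achiral, needs no asymmetric step and is drawn as one of several equilibrating enol tautomers; metal enolates count as the reactive form of the numbered carbonyl compound and get their own number only where they are pre-formed in a separate operation (the two lithium dianions).

**Step 1**
Reactants: 1 dimethyl malonate; 2 prenyl bromide (1-bromo-3-methylbut-2-ene)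
Product: 4 dimethyl 2,2-bis(3-methylbut-2-en-1-yl)malonate, via dimethyl prenylmalonate 3 (not isolated)
Conditions: NaH (2.4 equiv) added in portions to 1 + 2 (2.3 equiv), THF, 0 °C to reflux
Reagents that add atoms: prenyl bromide (compound 2), CC(C)=CCBr
Why: This is a malonic ester synthesis with two successive SN2 C-alkylations, in which the reactive allylic bromide and excess base carry 3 on to the quaternary diester, whose new centre bears two identical groups and is therefore no stereocentre.

**Step 2**
Reactants: 4 dimethyl 2,2-bis(3-methylbut-2-en-1-yl)malonate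
Product: 5 methyl 2-(hydroxymethyl)-5-methyl-2-(3-methylbut-2-en-1-yl)hex-4-enoate
Conditions: LiAlH(OtBu)3 (2.5 equiv), THF, reflux; then H2O, filter
Reagents that add atoms: none
Why: In this chemoselective hydride reduction the mild bulky reagent attacks only a malonate ester activated by its neighbour, so after one reduction the remaining ordinary hindered ester and the alkenes are left alone, and no stereocentre arises.

**Step 3**
Reactants: 5 methyl 2-(hydroxymethyl)-5-methyl-2-(3-methylbut-2-en-1-yl)hex-4-enoate
Product: 6 methyl 2-formyl-5-methyl-2-(3-methylbut-2-en-1-yl)hex-4-enoate (fragment A)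
Conditions: 2-iodoxybenzoic acid (IBX, 1.5 equiv), EtOAc, 75 °C; filter
Reagents that add atoms: none
Why: IBX oxidation of a primary alcohol stops at the aldehyde under neutral conditions that spare trisubstituted alkenes, and the aldehyde has no α-hydrogen, so it can neither enolise nor epimerise.

**Step 4**
Reactants: 7 benzoylacetone (1-phenylbutane-1,3-dione); 2 prenyl bromide
Product: 9 diketone 7-methyl-1-phenyloct-6-ene-1,3-dione (fragment B), via dilithium phenylbutadienediolate 8 (not isolated)
Conditions: LiN(iPr)2 (commercial solution, 2.1 equiv), THF, −78 to 0 °C; then 2 (1.0 equiv), −78 °C to rt; cold 1 M HCl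
Reagents that add atoms: prenyl bromide (compound 2), CC(C)=CCBr
Why: In this Hauser–Harris dianion γ-alkylation the last-formed and most basic terminal carbon of 8 takes the allylic bromide by SN2 while the central carbon stays masked as its enolate, and no stereocentre is formed.

**Step 5 (key fragment union)**
Reactants: 9 diketone 7-methyl-1-phenyloct-6-ene-1,3-dione (1.2 equiv); 6 methyl 2-formyl-5-methyl-2-(3-methylbut-2-en-1-yl)hex-4-enoate
Product: 11 aldol adduct methyl 3-hydroxy-2,2,4-tris(3-methylbut-2-en-1-yl)-5,7-dioxo-7-phenylheptanoate (racemic diastereomer mixture), via dilithium phenyloctatrienediolate 10 (not isolated)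
Conditions: LiN(iPr)2 (commercial solution, 2.5 equiv), THF, −78 to 0 °C; then 6 (1.0 equiv), −78 °C, 1 h; AcOH/THF quench at −78 °C
Reagents that add atoms: none
Why: This intermolecular aldol addition joins the only possible γ-carbanion of 10 to a non-enolisable aldehyde that far outruns the hindered ester at −78 °C, forming ring bond C5–C6, and the two new stereocentres arise without control, which is harmless because both are flattened in steps 6 and 7.

**Step 6**
Reactants: 11 aldol adduct
Product: 12 methyl 2,2,4-tris(3-methylbut-2-en-1-yl)-3,5,7-trioxo-7-phenylheptanoate (keto–enol mixture)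
Conditions: IBX (2.5 equiv), EtOAc, 75 °C; filter, use at once
Reagents that add atoms: none
Why: IBX oxidation of a β-hydroxy ketone to a β-diketone runs acid-free and base-free, which avoids retro-aldol cleavage and cyclodehydration and leaves active methylene groups and alkenes alone, while the carbinol centre is erased and C4 becomes a labile enolisable centre.

**Step 7**
Reactants: 12 methyl 2,2,4-tris(3-methylbut-2-en-1-yl)-3,5,7-trioxo-7-phenylheptanoate
Product: 13 target 2-benzoyl-3,5-dihydroxy-4,4,6-tris(3-methylbut-2-en-1-yl)cyclohexa-2,5-dien-1-one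
Conditions: KOtBu (3 equiv), degassed THF, Ar, 0 to 60 °C; cold 1 M HCl
Reagents that add atoms: none
Why: In this Dieckmann-type intramolecular Claisen condensation the carbanion between the benzoyl and C5 ketones attacks the ester, the only carbonyl not masked as an enolate, and the outcome is favoured because the gem-diprenyl effect helps six-ring closure, an aldol-type closure is blocked by the quaternary ester α-carbon, O-acylation is reversed by the liberated methoxide and the very acidic product is trapped as its dianion, leaving no stereocentre.

**Compound list**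
1 | dimethyl malonate | COC(=O)CC(=O)OC | starting material
2 | prenyl bromide (1-bromo-3-methylbut-2-ene) | CC(C)=CCBr | starting material
3 | dimethyl prenylmalonate (dimethyl 2-(3-methylbut-2-en-1-yl)malonate) | COC(=O)C(CC=C(C)C)C(=O)OC | intermediate
4 | dimethyl 2,2-bis(3-methylbut-2-en-1-yl)malonate | COC(=O)C(CC=C(C)C)(CC=C(C)C)C(=O)OC | intermediate
5 | methyl 2-(hydroxymethyl)-5-methyl-2-(3-methylbut-2-en-1-yl)hex-4-enoate | COC(=O)C(CO)(CC=C(C)C)CC=C(C)C | intermediate
6 | methyl 2-formyl-5-methyl-2-(3-methylbut-2-en-1-yl)hex-4-enoate | COC(=O)C(C=O)(CC=C(C)C)CC=C(C)C | intermediate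
7 | benzoylacetone (1-phenylbutane-1,3-dione) | CC(=O)CC(=O)c1ccccc1 | starting material
8 | dilithium phenylbutadienediolate (dilithium 1-phenylbuta-1,3-diene-1,3-diolate) | [Li+].[Li+].C=C([O-])C=C([O-])c1ccccc1 | intermediate
9 | 7-methyl-1-phenyloct-6-ene-1,3-dione | CC(C)=CCCC(=O)CC(=O)c1ccccc1 | intermediate
10 | dilithium phenyloctatrienediolate (dilithium 7-methyl-1-phenylocta-1,3,6-triene-1,3-diolate) | [Li+].[Li+].CC(C)=CCC=C([O-])C=C([O-])c1ccccc1 | intermediate
11 | methyl 3-hydroxy-2,2,4-tris(3-methylbut-2-en-1-yl)-5,7-dioxo-7-phenylheptanoate (racemic diastereomer mixture, no defined configuration) | COC(=O)C(CC=C(C)C)(CC=C(C)C)C(O)C(CC=C(C)C)C(=O)CC(=O)c1ccccc1 | intermediate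
12 | methyl 2,2,4-tris(3-methylbut-2-en-1-yl)-3,5,7-trioxo-7-phenylheptanoate | COC(=O)C(CC=C(C)C)(CC=C(C)C)C(=O)C(CC=C(C)C)C(=O)CC(=O)c1ccccc1 | intermediate
13 | 2-benzoyl-3,5-dihydroxy-4,4,6-tris(3-methylbut-2-en-1-yl)cyclohexa-2,5-dien-1-one (achiral) | CC(C)=CCC1=C(O)C(CC=C(C)C)(CC=C(C)C)C(O)=C(C(=O)c2ccccc2)C1=O | target

**Totals:** 7 steps. The longest linear sequence is 6 steps (steps 1, 2, 3, 5, 6, 7). Step 4 is the one-step side branch.

**Three steps most likely to fail**

Step 7 carries the highest risk. A stabilised enolate has to attack a neopentyl-type methyl ester, so the closure may stall or stop at the O-acylated enol lactone. The fallback swaps the order of the two ring bonds, so that the ring is closed by a far more reactive γ-carbanion. It sets out from 4 and 9 and comes back at 13. Diester 4 is half-saponified (KOH 1.05 equiv, MeOH, reflux, then cold dilute HCl) to 2-(methoxycarbonyl)-5-methyl-2-(3-methylbut-2-en-1-yl)hex-4-enoic acid F1. Oxalyl chloride with catalytic DMF in CH2Cl2 at 0 °C then gives methyl 2-(chlorocarbonyl)-5-methyl-2-(3-methylbut-2-en-1-yl)hex-4-enoate F2, which has no α-hydrogen and so cannot form a ketene. Soft enolisation of 9 with MgCl2/Et3N in MeCN at 0 °C lets F2 acylate the central carbon in a Claisen-type C-acylation that forms ring bond C2–C3. The product is methyl 4-benzoyl-9-methyl-2,2-bis(3-methylbut-2-en-1-yl)-3,5-dioxodec-8-enoate F3. LiN(iPr)2 (3 equiv, THF, −78 °C to rt) removes the methine proton and one proton of the only remaining α-CH2. That carbanion closes ring bond C5–C6 on the ester, and acid work-up gives 13.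

Step 5 is next. A secondary carbanion meets a neopentyl aldehyde, and the crowded aldolate may revert by retro-aldol. The fallback uses the unhindered primary dianion and postpones the third prenyl group to the end. It sets out from 6 and 8 (made from 7 as in step 4) and comes back at 13. Aldol addition at −78 °C gives methyl 3-hydroxy-2,2-bis(3-methylbut-2-en-1-yl)-5,7-dioxo-7-phenylheptanoate F4. IBX in hot EtOAc then gives methyl 2,2-bis(3-methylbut-2-en-1-yl)-3,5,7-trioxo-7-phenylheptanoate F5. KOtBu in THF closes the ring to 2-benzoyl-3,5-dihydroxy-4,4-bis(3-methylbut-2-en-1-yl)cyclohexa-2,5-dien-1-one F6. Its dianion (KOH 2 equiv, water, 0 °C) is C-alkylated at the only unsubstituted ring carbon with 2 (1.0 equiv) to give 13. The bromide is limited to one equivalent to hold back the tetraprenyl by-product.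

Step 6 is third. The enolised diketone can be over-oxidised at its active methylene. The hydroxy diketone or the product triketone can also cyclodehydrate to a pyranone. The fallback drops the redox detour and forms the same bond at the ketone level by a crossed Claisen condensation. It sets out from 4 and 10 (made from 9 as in step 5, here with 3.1 equiv LiN(iPr)2 so that the more acidic product does not quench the dianion) and comes back at 12. The non-enolisable diester 4 is added in THF at 0 °C and the mixture is warmed to 40 °C. The reaction is slower for steric reasons, but nothing else in the flask can enolise or self-condense. This way skips steps 2, 3, 5 and 6 and makes no new compound (F0).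

**Further compounds**
F1 | step 7 | 2-(methoxycarbonyl)-5-methyl-2-(3-methylbut-2-en-1-yl)hex-4-enoic acid | COC(=O)C(CC=C(C)C)(CC=C(C)C)C(=O)O
F2 | step 7 | methyl 2-(chlorocarbonyl)-5-methyl-2-(3-methylbut-2-en-1-yl)hex-4-enoate | COC(=O)C(CC=C(C)C)(CC=C(C)C)C(=O)Cl
F3 | step 7 | methyl 4-benzoyl-9-methyl-2,2-bis(3-methylbut-2-en-1-yl)-3,5-dioxodec-8-enoate | COC(=O)C(CC=C(C)C)(CC=C(C)C)C(=O)C(C(=O)c1ccccc1)C(=O)CCC=C(C)C
F4 | step 5 | methyl 3-hydroxy-2,2-bis(3-methylbut-2-en-1-yl)-5,7-dioxo-7-phenylheptanoate | COC(=O)C(CC=C(C)C)(CC=C(C)C)C(O)CC(=O)CC(=O)c1ccccc1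
F5 | step 5 | methyl 2,2-bis(3-methylbut-2-en-1-yl)-3,5,7-trioxo-7-phenylheptanoate | COC(=O)C(CC=C(C)C)(CC=C(C)C)C(=O)CC(=O)CC(=O)c1ccccc1
F6 | step 5 | 2-benzoyl-3,5-dihydroxy-4,4-bis(3-methylbut-2-en-1-yl)cyclohexa-2,5-dien-1-one | O=C1C=C(O)C(CC=C(C)C)(CC=C(C)C)C(O)=C1C(=O)c2ccccc2
F0 | step 6 | none | none
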